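The runs were generated by integration for substances that don't exist, noise included.

all flasks: substrate 0.10 M
- south-east: first nucleophile 0.25 equiv; second nucleophile 2 equiv; protic impurity 5 mM; run made earlier
- north-west: first nucleophile 1 equiv; second nucleophile 2 equiv; protic impurity 5 mM; run made earlier
- west: first nucleophile 0.50 equiv; second nucleophile 1 equiv; protic impurity 5 mM; run made earlier
- flask: first nucleophile 0.500 equiv; second nucleophile 2.00 equiv; protic impurity 5.00 mM; time 3.0 h

| run | time / min | other capture product / % | target / % |
|---|---|---|---|
| south-east | 8.00 | 75.0 | 4.9 |
| south-east | 15.0 | 75.5 | 4.3 |
| south-east | 25.0 | 75.7 | 4.2 |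
| south-east | 40.0 | 74.9 | 3.6 |
| south-east | 60.0 | 75.1 | 5.1 |
| south-east | 120 | 75.7 | 3.5 |
| north-west | 8.00 | 28.6 | 13.0 |
| north-west | 15.0 | 29.5 | 11.8 |
| north-west | 25.0 | 29.7 | 12.9 |
| north-west | 40.0 | 29.2 | 12.3 |
| north-west | 60.0 | 28.6 | 12.6 |
| north-west | 120 | 29.3 | 12.5 |
| west | 10.0 | 51.2 | 8.5 |
| west | 25.0 | 51.7 | 8.4 |
| west | 50.0 | 50.3 | 9.0 |
| west | 80.0 | 50.0 | 8.8 |
| west | 120 | 50.6 | 7.2 |

(scatter of a reading: 0.5 percentage points)

- what may be going on: intermediate -> side product; first nucleophile + protic impurity -> quenched reagent; target <-> isomer of the product; first nucleophile + intermediate -> target; substrate -> intermediate; second nucleophile + intermediate -> other capture product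

- share of other capture product in other capture product plus target at 5.0 s
- share of other capture product in other capture product plus target at 4.0 min
- share of other capture product in other capture product plus target at 3.0 h
- which of other capture product and target there is more of at 3.0 h

Take it that substrate gives an intermediate. First nucleophile captures it as target, second nucleophile captures it as other capture product, and it can also fall to side product. Protic impurity quenches first nucleophile, and target exchanges with its isomer.

1. Subtract the impurity from the first nucleophile, assuming its full charge is quenched. Let B and D be first and second nucleophile in equiv of substrate. The north-west run then counts as B = 0.950 and D = 2.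

2. Take the first rung, capture. Let S be the first nucleophile's capture rate constant over the second nucleophile's. Target forms S·B/D times as fast as other capture product, so dB/dD = S·B/D. This integrates to ln(B at start / B at end) = S·ln(D at start / D at end).

3. Read S from the north-west run. Its other capture product is flat from the first sample, with mean 29.2%. Neglect side product and count the rest as target plus isomer. That ends at B = 0.242 and D = 1.71, giving S = 8.69, the selectivity factor: how many times faster first nucleophile captures intermediate than second nucleophile does at equal concentration.

4. Go to the flask, early on. Counting the impurity as quenched, B = 0.450, and before target turns to isomer the kinetic share of other capture product is D/(D + S·B). My estimate for 5.0 s is 33.8%.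

5. Go to the flask, at the end. The same integral gives other capture product 57.7%. Next rung, the isomer: the west run reads mean target 8.38% out of 0.450 equiv, taken as all captured. Scaled to the flask, that is target 7.87%, so other capture product leads, with share 88.0%. Last rung: the readings stay flat to 120 min, so I hold this for 3.0 h. No run was sampled at 4.0 min, so I place that share between my two.

The forecast gives 40% at 5.0 s, 82% at 4.0 min, 87% at 3.0 h and more other capture product, on this ground: “The yields are flat from the first sample, so everything is over by 8 min”. Its capture ratio is about 7, lower than my S.

The flask gives 36.4% at 5.0 s, 85.2% at 4.0 min and 87.6% at 3.0 h, with 55.1% other capture product against 7.82% target, so the forecast held.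

    intermediate → side product (k = 0.00660 s⁻¹)
    first nucleophile + protic impurity → quenched reagent (k = 1.80 M⁻¹ s⁻¹)
    target ⇌ isomer of the product (K = 4.60, k = 0.0110 s⁻¹)
    first nucleophile + intermediate → target (k = 17.0 M⁻¹ s⁻¹)
    substrate → intermediate (k = 0.0640 s⁻¹)
    second nucleophile + intermediate → other capture product (k = 2.00 M⁻¹ s⁻¹)

The comparison is S·B against D: in this flask, with B net of impurity, S·B/D is 1.96, so my share is 33.8% beside the 36.4% found at 5.0 s. In the neighbour flask with 1.20 equiv of first nucleophile, S·B/D is 5.00, so the same share comes to 16.7%, beside the 18.2% found.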